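The flasks below are neighbours: one charge of Z and L, put in by different routes.

| flask | Z | L | time | remark |
|---|---|---|---|---|
| gamma | 0.065 M | 1.05 equiv (fed, over 8.0 h) | 10 h | all else is in the flask from the start; the feed brings no volume worth counting |
| zeta | 0.065 M | 1.05 equiv (in portions, 3, over 8.0 h) | 10 h | first portion at the start, last at 8.0 h |
| eta | 0.065 M (fed, over 8.0 h) | 1.05 equiv | 10 h | all else is in the flask from the start; the feed brings no volume worth counting |
| alpha | 0.065 M | 1.05 equiv | 10 h | everything together at the start |

    Z + L → Z.L, rate k1*[Z]*[L]^0.5 (k1 = 8.5 × 10⁻⁴ L⁰·⁵ mol⁻⁰·⁵ s⁻¹)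
    Z + Z.L → Z.Z.L (k2 = 0.0034 L mol⁻¹ s⁻¹)
    L ⇌ G (K3 = 1.3, k3 = 1.6 × 10⁻⁴ s⁻¹)
    L + Z.L → L.Z.L (k4 = 7.7 × 10⁻⁵ L mol⁻¹ s⁻¹)

- a species is counted by the Z in it: one Z.Z.L counts as two
- run time (gamma): 10 h

* which flask leads in amount of Z.L, in percent of the Z charged ("all alike" within 1.5 percentage points) (gamma / zeta / eta / alpha / all alike)
* how much Z.L is there at the end, in percent of the Z charged: gamma
* how much Z.L is there at the end, in percent of the Z charged: zeta
* how much Z.L is there at the end, in percent of the Z charged: eta
* how much Z.L is there at the end, in percent of the Z charged: alpha

Does low Z protect Z.L? The first and second steps both carry Z, so Z cancels from their ratio, a selectivity factor. Let p be the fraction of the Z charge standing as Z.L, and λ the free L as a fraction of the same charge. The ratio is then s√λ/p, where s is the first rate constant over the second, divided by the square root of the Z concentration charged. This balance number is 0.981. Z.L gains on these two steps while p stands below b = s√λ, and loses above it.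

How much L is free? L relaxes towards G with a half-life of 0.680 h, far shorter than the feed time of 8.0 h. With that half-life shorter than the feed time, free L tends towards 43.5% of the pool of L and G. In alpha, b opens at 100%, relaxation with no uptake takes it to 66.3%, and Z lives 1.25 h against the full charge. Eta's low Z does not enter the ratio, and its L has the same relaxation half-life. Zeta's first portion opens at b = 58.0%, lower than alpha's opening.

Where does it end? With Z used up, each Z.L has cost one L and each Z.Z.L one L for two Z. Leaving L.Z.L aside and setting p equal to b on the remaining pool gives an estimate of 38.6%. My reckoning puts alpha first, near that value, with eta below it and gamma and zeta lower.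

The forecast differs on the leader: it names eta, in its words “keeping Z low against plentiful L (eta) should do best”. It gives gamma 31%, zeta 25%, eta 37% and alpha 35%.

Alpha leads with 36.2%, ahead of eta at 33.6%, gamma at 26.5% and zeta at 22.7%. After 10.0 h, alpha holds L at 14.5% of its own charge and Z at 0.201%. That L gives b = 38.2%. Just before its last portion, after 8.00 h, zeta holds L at 4.75% of its own charge, which gives b = 21.9%, and Z.L stands at 20.3%.

The numbers are those of an exercise; the rest is arithmetic.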